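A small charge in the next run would spare material, so before I cut the starting material I want to know what the cut costs in target.

    starting material ⇌ target (K1 = 1.4, k1 = 0.045 s⁻¹, Ea1 = 90.0 kJ mol⁻¹, ΔH1 = −8.00 kJ mol⁻¹)
    starting material ⇌ isomer of the product (K2 = 2.6, k2 = 0.0012 s⁻¹, Ea2 = 121 kJ mol⁻¹, ΔH2 = −27.0 kJ mol⁻¹)
    target → over-reaction product (k3 = 9.0 × 10⁻⁶ s⁻¹, Ea3 = 119 kJ mol⁻¹)
    crystals ⇌ target, rate k4*(cs4 - [target]) while solid is left; crystals form when [target] > cs4 (cs4 = 27 mM, k4 = 1.3 s⁻¹)
    (constants at 110 °C)

common to all: starting material 2.4 M; time 50 s

|  | temperature |
|---|---|
| south | 110 °C |
| north-west | 118 °C |

- amounts and yields of target count crystals too
- given per volume of solution although it is solid: crystals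
- all constants are for 110 °C and move with temperature by the activation energies and enthalpies

- which of these there is most of at the end, counted by the starting material in it, south (isomer of the product / target / starting material)
- which of these there is most of at the end, counted by the starting material in it, north-west (isomer of the product / target / starting material)
- final amount of the leader among these, as a percentage of the starting material charged, in south
- final amount of the leader among these, as a percentage of the starting material charged, in north-west

I solve the flask at both ends and join them. Let S be the concentration of starting material, c its charge, s the solubility of the target and K the equilibrium constant between starting material and target.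

At the late end, dissolved target goes to crystals much faster than it returns to starting material, so I take it as near s, and while solid is left the reversible step balances at a floor F = s/K, the level towards which the starting material falls. In south 19.3 mM is 0.804 % of the charge. F is a concentration, so its share F/c grows as c shrinks, and that share is the cost I am pricing.

At the early end, first crystals need about 0.250 s, which is far shorter than the run. Dissolved target then goes to crystals much faster than it returns. So I take S to fall pseudo-first-order towards F with k, the sum of the two forward constants, 0.0462 s⁻¹ in south, a half-life of 15.0 s. The over-reaction is far slower than the forward step to target, so I drop it.

Joined, S = F + (c − F)·exp(−k·t). By this reckoning south keeps 10.6 % as starting material. The isomer takes its forward share of the rest, 2.32 %, which leaves target at 87.0 %.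

In north-west k becomes 0.0828 s⁻¹ and the floor 20.3 mM. That gives starting material 2.42 %, isomer 3.07 % and target 94.5 %.

My decision for north-west: I accept a loss of 6 points of target, and I expect the floor's share to take it at c = 0.297 M, so I charge no lower.

The forecast names target for south and target for north-west, at 86.4 % and 94.1 %, less than my figures, reasoning that “the target crystallises quickly”.

The flask gives target in south at 86.4 % and target in north-west at 94.1 %, against my 87.0 % and 94.5 %. South read at 500 s holds 0.808 % as starting material, where the floor's share is 0.804 %. At a charge of 0.306 M I reckon the north-west floor's share at 6.63 %, which is 5.8 percentage points more than at 2.4 M. With the time and all other amounts held, the target in north-west has moved by 6 points at 0.306 M, against the 0.297 M I reckoned.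

(The constants are assumed; the rest is arithmetic.)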